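The closed, stirred vessel holds twice the Q of the birch run, with X and J as before, and is read at 15 min, while the birch readings stop at 3.00 min.

- birch: Q 1 M; X 0.020 M; J 50 mM; run made earlier
- flask: Q 2.0 M; X 0.0200 M; J 50 mM; time 15 min

birch run (percent of the Q charged)

| time / min | L / % | Q / % |
|---|---|---|
| 0.200 | 0.6 | 99.8 |
| 0.667 | 1.4 | 98.6 |
| 1.00 | 2.0 | 97.7 |
| 1.50 | 4.0 | 96.6 |
| 2.50 | 5.1 | 94.4 |
| 3.00 | 7.3 | 92.9 |

(standard deviation of a reading: 0.5 percentage points)

- the average divides the monomer in chains by the number of chains begun, living and dead together
- the analysis behind the earlier runs scatters by 0.5 percentage points, standard deviation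
- the earlier runs do not show the number of chains; that part of a forecast is a guess

* average number of monomer units in a chain (chains begun, living or dead) at 15 min
* part of the Q that has reacted at 15 min

The table is read through the natural logarithm of charged Q over Q left, divided by the time: 0.0245 min⁻¹ in the last row, the fractional rate of Q, or pseudo-first-order constant. The Q column gives 0.0233 min⁻¹ at 1.00 min and 0.0231 min⁻¹ at 2.50 min, so these later readings lie close together. Column against column, L stands at 7.3% in the last row, where Q has lost 7.10%.

If this constant holds at the larger charge and out to 15 min, a reckoning gives 30.8% reacted, or 0.616 M in chains. Counting one chain per J, with 50 mM charged, this guess gives a dp of 12.3.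

The forecast gives 30% and a dp of 11, both below this reckoning, and warns that “X could slowly kill active chains”.

The flask gives 30.5% and a dp of 10.9.

    Q + J → E + L (k = 0.410 L mol⁻¹ min⁻¹)
    Q + E → L + E, rate k2*[E]*[Q] (k = 0.600 L mol⁻¹ min⁻¹)
    E + X → G (k = 5.30 L mol⁻¹ min⁻¹)
    Q → Z (k = 0.00260 min⁻¹)

The flask's fractional rate over the whole time is 0.0243 min⁻¹, beside the 0.0245 min⁻¹ read from the birch run. At 15.0 min the flask holds Q at 69.5%, L at 27.2% and Z at 3.24%, so part of the lost Q stands outside the chains. A neighbour flask charged with 0.050 M of X, other charges and the time held, reacts 21.1% of its Q, against the 30.8% that the constant foretells, and its fractional rate comes to 0.0158 min⁻¹.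

(The readings were computed from invented constants; noise was put on by code.)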